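The earlier runs and the new flask are simulated for an exercise, and the scatter is random.

Work in logs. I want the selectivity c_E/c_Q of the flask, and alpha is that same flask, followed so far.

| setting | alpha | theta | flask |
|---|---|---|---|
| D | 0.20 M | 0.10 M | 0.20 M |
| L | 0.22 M | 0.22 M | 0.220 M |
| remark | the very flask that is asked about, followed so far | run made earlier |  |
| time |  |  | 15 d |

| run | time / d | E / % | Q / % |
|---|---|---|---|
| alpha | 1.67 | 15.2 | 16.2 |
| alpha | 3.00 | 13.5 | 17.6 |
| alpha | 5.00 | 9.6 | 20.4 |
| alpha | 6.00 | 10.0 | 21.8 |
| theta | 2.50 | 21.8 | 20.7 |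
| theta | 5.00 | 22.4 | 24.4 |
| theta | 8.00 | 20.5 | 28.1 |
| theta | 10.0 | 20.4 | 28.1 |

(scatter of a reading: 0.5 percentage points)

- ratio of E to Q at 30 min
- ratio of E to Q at 15 h
- ratio of E to Q at 15 d
- which of E and Q there is more of at 15 d

The two early times lie before the first reading, so I reckon the late ratio. I take it to fall steadily in lg from the last reading, at 6.00 d:

lg(c_E/c_Q at 15 d) = lg(c_E/c_Q at 6.00 d) − (15 d − 6.00 d)/T

Which input matters? One standard deviation on the last E reading moves the lg ratio by 0.0212, and on the last Q reading by 0.00985. Both are small against the size of that lg ratio, 0.338, so I start from the reading 0.459. T matters: it divides the whole stretch of 9.00 d.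

Alpha falls from 0.938, which gives T = 13.9 d, the decade time, the days in which the ratio falls by a power of ten. Theta, with half the D, reads a longer one, 46.4 d. I expect alpha's T to lengthen towards that as alpha runs on. The two values give:

alpha's T: 0.104
theta's T: 0.294

I commit to the middle in logs, 0.174, with Q ahead.

The forecast says “each run flattens at its own plateau”, and gives 1.25, 1.1 and 0.45, with Q ahead. Its late ratio is higher than mine.

The flask gives 3.38, 1.30 and 0.285, with Q ahead, 25.7% against 7.33% of E. D stands at 51.7% of its charge at 1.50 d and 8.95% at 15.0 d. From the reading at 6.00 d to the computed ratio at 15 d, the decade time comes on average to 43.5 d, longer than 13.9 d and shorter than 46.4 d.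

    D ⇌ X (K = 0.0250, k = 0.0568 /h)
    D + L → E (k = 0.106 /M/h)
    L + X → Q (k = 3.42 /M/h)
    L ⇌ J (K = 5.38, k = 0.0479 /h)
    D + E → Z (k = 0.136 /M/h)

A neighbour flask holds 0.055 M of L, its D and its time as in the flask; there 13.9 d carries the computed 1.10 at 15 h down to 0.102 at 15 d. The neighbour's computed ratio at 15 d is 0.0646, with 65.2% of its D still there.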